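(The earlier runs and the new flask stem from a simulated flask with constants of no real substance, and the scatter is random.)

The amounts in this flask, followed up to 20.0 h, show target falling while isomer of the product rises, and the two change places between 5.00 h and 10.0 h.

in all of them: substrate 0.20 M; free catalyst 0.99 mol%
- eta: reagent 0.90 equiv; the very flask that is asked about, followed so far
- flask: reagent 0.900 equiv; time 50 h

eta run (percent of the substrate charged)

| time / h | target / % | isomer of the product / % |
|---|---|---|
| 5.00 | 36.7 | 24.5 |
| 10.0 | 27.3 | 37.1 |
| 15.0 | 21.2 | 47.6 |
| 20.0 | 15.8 | 54.7 |

(readings scatter by 0.5 percentage points)

- the numbers in the tables scatter by 0.5 percentage points (one standard deviation)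

* ratio of target to isomer of the product at 6.0 min
* ratio of target to isomer of the product at 50 h
* which of target and isomer of the product there is more of at 50 h

The bench rule is to treat the fall of c(target) as pseudo-first-order and read one number from it: the target lifetime, the span of the readings divided by the natural logarithm of the factor by which target fell across that span. In this flask the reading is 17.8 h. The early time is 0.00562 lifetimes, so the ratio there shows how the two were made rather than how target is lost. The latest time is 2.81 lifetimes, so the ratio there shows the loss; control changes hands in between.

From the last reading, our rule leaves 2.93% target at 50 h. Dividing that by the last isomer reading gives a ratio of 0.0535; dividing it instead by 0.90 equiv, taking the reagent charge as turned wholly into isomer, one for one, gives 0.0326. But the rule has a border. Between the first and last readings, target plus isomer rose by 0.445 of target's fall, so if any of that new material passes through target, our amount is too low.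

The forecast gives 5 early, 0.045 late and isomer of the product ahead, warning that “the burst may not be finished by 6 min”. Its late ratio lies below the higher of our two.

The flask gives 5.13 early and 0.0771 late, with isomer of the product ahead at 74.3% against 5.73% target.

    substrate + reagent ⇌ target (K = 15.0 M⁻¹, k = 9.50 × 10⁻⁴ M⁻¹ s⁻¹)
    substrate + reagent ⇌ isomer of the product (K = 480 M⁻¹, k = 1.80 × 10⁻⁴ M⁻¹ s⁻¹)
    target + free catalyst ⇌ isomer of the product + free catalyst, rate k3*[free catalyst]*[target] forward; the back reaction follows from the equilibrium constant (k = 0.00730 M⁻¹ s⁻¹)
    free catalyst + target → spent catalyst (k = 3.70 × 10⁻⁵ M⁻¹ s⁻¹)

At 50.0 h, the flask holds free catalyst at 80.3% and spent catalyst at 19.7% of the catalyst charged. Target in the flask is about twice our reckoned amount, and its lifetime averaged from 5.00 h to 50 h is 24.5 h, longer than our reading of 17.8 h. In the neighbour flask with 0.230 equiv reagent, we take that charge as turned at the start, split by the first flask's early ratio 5.13, and let target decay with our reading of 17.8 h, which gives an estimate of 1.16% target at 50 h. The computed neighbour flask holds 1.18% target, at a ratio of 0.0556.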